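**Retrosynthetic overview**

1. The target is read as the methanolysis product of a dihydrocoumarin lactone (C7–O to the side-chain carboxyl) fused to a 2,3-dimethylchroman-4-one; the cis C3 centre is set last, by kinetic protonation of the C3=C4 silyl enol ether.
2. Key disconnections: C3–C4 (carbene-catalysed intramolecular hydroacylation of an O1–CH(CH3)–CH=CH2 ether by the C4 aldehyde) and C8–C(benzylic) plus the lactone C–O (carbene-catalysed 1,4-transfer of a hex-2-enoyl group parked on O7), both in one operation on aryl ester 8.
3. Enabling feature: in the chromanone ring the C4 carbonyl sits on C4a next to C8a–O1 and C3 bears a methyl group, which is the retron of an aldehyde adding across a vinyl group held on O1. On the benzene ring C8 is the only unsubstituted carbon, ortho to the C7 oxygen and activated by three oxygens, so an enoyl group on O7 can be delivered to it.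
4. Ring order: benzene ring from 2,4,6-trihydroxybenzaldehyde (its formyl carbon becomes C4); temporary lactone ring first and chromanone ring (closed through C3–C4) second, both in step 5; the lactone ring is opened again in step 6.
5. Stereocentres: C2 from (S)-but-3-en-2-ol by Mitsunobu inversion, the benzylic centre by the chiral carbene, C3 by kinetic protonation.

Key step: step 5

Remarks: atom numbers (O1, C2, C3, C4, C4a, C5–C8, C8a) follow the chromanone numbering of the target throughout. Assumption: the (5aS,10bR) triazolium salt is taken to deliver the (R) benzylic centre; should the facial sense be the opposite, its (5aR,10bS) antipode is used with no other change.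

**Route**

Step 1
Reactants: 1 2,4,6-trihydroxybenzaldehyde; 2 1-bromo-3-methylbut-2-ene (prenyl bromide)
Product: 3 2,4,6-trihydroxy-3-(3-methylbut-2-en-1-yl)benzaldehyde
Conditions: 10% aq KOH, 0 °C
Reagents that add atoms: none
Why: Base-mediated C-alkylation of the acylphloroglucinol phenolate (SN2 on the allylic bromide) should give the mono-C-prenyl aldehyde; the two free ring carbons of 1 are equivalent, so no regiochemical question arises, and water as solvent favours C- over O-alkylation.

Step 2
Reactants: 3 2,4,6-trihydroxy-3-(3-methylbut-2-en-1-yl)benzaldehyde; 4 (2E)-hex-2-enoic acid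
Product: 5 4-formyl-3,5-dihydroxy-2-(3-methylbut-2-en-1-yl)phenyl (2E)-hex-2-enoate
Conditions: N,N'-diisopropylcarbodiimide, 4-(dimethylamino)pyridine (5 mol %), THF/CH2Cl2, −20 °C
Reagents that add atoms: none
Why: Steglich esterification should occur at the hydroxyl para to the formyl group, the only one not held in a hydrogen bond to the aldehyde, so that the hex-2-enoyl group both protects O7 and is stored there as the future side chain.

Step 3
Reactants: 5 4-formyl-3,5-dihydroxy-2-(3-methylbut-2-en-1-yl)phenyl (2E)-hex-2-enoate; 6 (2S)-but-3-en-2-ol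
Product: 7 5-[(2R)-but-3-en-2-yloxy]-4-formyl-3-hydroxy-2-(3-methylbut-2-en-1-yl)phenyl (2E)-hex-2-enoate
Conditions: PPh3, diisopropyl azodicarboxylate, THF, 0 °C to 25 °C
Reagents that add atoms: none
Why: Mitsunobu etherification with inversion at the carbinol carbon turns the (S)-alcohol into the (R)-aryl ether and thereby sets C2; of the two chelated hydroxyls the one next to the aromatic C–H should react, the one between formyl and prenyl being much more hindered.

Step 4
Reactants: 7 5-[(2R)-but-3-en-2-yloxy]-4-formyl-3-hydroxy-2-(3-methylbut-2-en-1-yl)phenyl (2E)-hex-2-enoate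
Product: 8 5-[(2R)-but-3-en-2-yloxy]-3-[(tert-butyldimethylsilyl)oxy]-4-formyl-2-(3-methylbut-2-en-1-yl)phenyl (2E)-hex-2-enoate
Conditions: TBSOTf, 2,6-lutidine, CH2Cl2, −78 °C to 0 °C
Reagents that add atoms: tert-butyldimethylsilyl trifluoromethanesulfonate, CC(C)(C)[Si](C)(C)OS(=O)(=O)C(F)(F)F
Why: Silyl triflate silylation of the remaining hindered, hydrogen-bonded phenol removes the only acidic proton of the substrate, which would otherwise protonate the carbene in step 5.

Step 5
Reactants: 8 5-[(2R)-but-3-en-2-yloxy]-3-[(tert-butyldimethylsilyl)oxy]-4-formyl-2-(3-methylbut-2-en-1-yl)phenyl (2E)-hex-2-enoate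
Product: 10 (2R,3R,10R)-5-[(tert-butyldimethylsilyl)oxy]-2,3-dimethyl-6-(3-methylbut-2-en-1-yl)-10-propyl-2,3,9,10-tetrahydro-4H,8H-pyrano[2,3-f]chromene-4,8-dione, via dihydrocoumarin aldehyde 9 (not isolated)
Conditions: (5aS,10bR)-2-mesityl-5a,10b-dihydro-4H,6H-indeno[2,1-b][1,2,4]triazolo[4,3-d][1,4]oxazin-2-ium chloride (20 mol %), N,N-diisopropylethylamine (30 mol %), 1,4-dioxane, 25 °C, then 100 °C
Reagents that add atoms: none
Why: Proposed new method: one chiral triazolylidene is asked to run, in the same flask, two carbene cycles that are each known on simpler substrates but have not been coupled or shown on an acylphloroglucinol — first acyl transfer from the activated aryl enoate to the carbene with Michael-type (Coates–Claisen-like) C-addition of the released aryloxide to the α,β-unsaturated acyl azolium (closest known: carbene-catalysed rearrangements of α,β-unsaturated enol esters and annulations of unsaturated acyl azoliums with naphthols), then carbene-catalysed intramolecular hydroacylation of an unactivated alkene (closest known: 2-allyloxybenzaldehydes to 3-methylchroman-4-ones). At 25 °C the carbene attacks the ester carbonyl of 8, whose leaving group is a para-formyl aryloxide, the ion pair recombines through C8 onto the β-carbon, and the saturated acyl azolium is captured by the C7 oxygen, which closes the lactone ring by 6-exo-trig acyl substitution and releases the carbene together with 9. At 100 °C the carbene adds to the aldehyde of 9 and the resulting enaminol carbon (C4) attacks the internal alkene carbon (C3) while its O–H proton is passed to the terminal CH2 in a concerted five-centre, Conia-ene-like array, which forms the C3–C4 bond, closes the chromanone ring in a 6-exo-trig mode and creates the C3 methyl group. The benzylic centre is set by the catalyst (the indane wall leaves one face of the acyl azolium open to the aryloxide), C2 is carried through untouched, and C3 arises under substrate control (allylic strain in the cyclic array, trans expected) and is deliberately left for correction in step 7. The step needs site selectivity for C8, secured because C8 is the only unsubstituted ring carbon ortho to the C7 oxygen and is activated by three oxygens while C6 (prenyl) and C4a (formyl) cannot rearomatize, and it needs the ester to react before the aldehyde, secured by the temperature program and by the hindered, electron-rich 2,6-dioxygenated aldehyde; Markovnikov 6-exo closure over 7-endo is inherent in the five-centre proton transfer. Running the ester cycle first also blocks C8, so the aryl butenyl ether has no free ortho position for a Claisen rearrangement when the mixture is heated, and the silyl ether keeps the C5 phenol from protonating the carbene.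

Step 6
Reactants: 10 (2R,3R,10R)-5-[(tert-butyldimethylsilyl)oxy]-2,3-dimethyl-6-(3-methylbut-2-en-1-yl)-10-propyl-2,3,9,10-tetrahydro-4H,8H-pyrano[2,3-f]chromene-4,8-dione
Product: 11 methyl (3R)-3-[(2R,3R)-5,7-dihydroxy-2,3-dimethyl-6-(3-methylbut-2-en-1-yl)-4-oxo-3,4-dihydro-2H-chromen-8-yl]hexanoate
Conditions: K2CO3 (2 equiv), MeOH, 0 °C; then AcOH
Reagents that add atoms: methanol, CO
Why: Methoxide-mediated transesterification opens the aryl-ester lactone to the methyl ester and the free C7 phenol, and the same conditions cleave the aryl silyl ether ortho to the ketone; C3 is not controlled at this stage and is expected mainly trans, any cis epimer (13) being carried on.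

Step 7
Reactants: 11 methyl (3R)-3-[(2R,3R)-5,7-dihydroxy-2,3-dimethyl-6-(3-methylbut-2-en-1-yl)-4-oxo-3,4-dihydro-2H-chromen-8-yl]hexanoate
Product: 13 methyl (3R)-3-[(2R,3S)-5,7-dihydroxy-2,3-dimethyl-6-(3-methylbut-2-en-1-yl)-4-oxo-3,4-dihydro-2H-chromen-8-yl]hexanoate, via tris(trimethylsilyl) enol ether 12 (not isolated)
Conditions: TMSOTf, Et3N, CH2Cl2, 0 °C to 25 °C; then HF·pyridine, pyridine, THF, −40 °C
Reagents that add atoms: none
Why: Soft enolization (silyl triflate and amine) converts both C3 epimers into one silyl enol ether, and fluoride-assisted kinetic C-protonation should occur anti to the C2 methyl group, which is pseudoaxial to avoid A(1,2) strain with the C3 methyl group, so that the cis (2R,3S) ketone results while the aryl silyl ethers are cleaved in the same operation (kinetic protonation of an enol derivative).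

**Compound list**

1 | 2,4,6-trihydroxybenzaldehyde | O=Cc1c(O)cc(O)cc1O | starting material
2 | 1-bromo-3-methylbut-2-ene (prenyl bromide) | CC(C)=CCBr | starting material
3 | 2,4,6-trihydroxy-3-(3-methylbut-2-en-1-yl)benzaldehyde | O=Cc1c(O)cc(O)c(CC=C(C)C)c1O | intermediate
4 | (2E)-hex-2-enoic acid | CCC/C=C/C(=O)O | starting material
5 | 4-formyl-3,5-dihydroxy-2-(3-methylbut-2-en-1-yl)phenyl (2E)-hex-2-enoate | CCC/C=C/C(=O)Oc1cc(O)c(C=O)c(O)c1CC=C(C)C | intermediate
6 | (2S)-but-3-en-2-ol | C[C@H](O)C=C | starting material
7 | 5-[(2R)-but-3-en-2-yloxy]-4-formyl-3-hydroxy-2-(3-methylbut-2-en-1-yl)phenyl (2E)-hex-2-enoate | CCC/C=C/C(=O)Oc1cc(O[C@H](C)C=C)c(C=O)c(O)c1CC=C(C)C | intermediate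
8 | 5-[(2R)-but-3-en-2-yloxy]-3-[(tert-butyldimethylsilyl)oxy]-4-formyl-2-(3-methylbut-2-en-1-yl)phenyl (2E)-hex-2-enoate | CCC/C=C/C(=O)Oc1cc(O[C@H](C)C=C)c(C=O)c(O[Si](C)(C)C(C)(C)C)c1CC=C(C)C | intermediate
9 | (4R)-5-[(2R)-but-3-en-2-yloxy]-7-[(tert-butyldimethylsilyl)oxy]-8-(3-methylbut-2-en-1-yl)-2-oxo-4-propyl-3,4-dihydro-2H-chromene-6-carbaldehyde | CCC[C@@H]1CC(=O)Oc2c1c(O[C@H](C)C=C)c(C=O)c(O[Si](C)(C)C(C)(C)C)c2CC=C(C)C | intermediate
10 | (2R,3R,10R)-5-[(tert-butyldimethylsilyl)oxy]-2,3-dimethyl-6-(3-methylbut-2-en-1-yl)-10-propyl-2,3,9,10-tetrahydro-4H,8H-pyrano[2,3-f]chromene-4,8-dione | CCC[C@@H]1CC(=O)Oc2c1c3O[C@H](C)[C@@H](C)C(=O)c3c(O[Si](C)(C)C(C)(C)C)c2CC=C(C)C | intermediate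
11 | methyl (3R)-3-[(2R,3R)-5,7-dihydroxy-2,3-dimethyl-6-(3-methylbut-2-en-1-yl)-4-oxo-3,4-dihydro-2H-chromen-8-yl]hexanoate | CCC[C@H](CC(=O)OC)c1c(O)c(CC=C(C)C)c(O)c2c1O[C@H](C)[C@@H](C)C2=O | intermediate
12 | methyl (3R)-3-[(2R)-2,3-dimethyl-6-(3-methylbut-2-en-1-yl)-4,5,7-tris(trimethylsilyloxy)-2H-chromen-8-yl]hexanoate | CCC[C@H](CC(=O)OC)c1c(O[Si](C)(C)C)c(CC=C(C)C)c(O[Si](C)(C)C)c2c1O[C@H](C)C(C)=C2O[Si](C)(C)C | intermediate
13 | methyl (3R)-3-[(2R,3S)-5,7-dihydroxy-2,3-dimethyl-6-(3-methylbut-2-en-1-yl)-4-oxo-3,4-dihydro-2H-chromen-8-yl]hexanoate | CCC[C@H](CC(=O)OC)c1c(O)c(CC=C(C)C)c(O)c2c1O[C@H](C)[C@H](C)C2=O | target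

**Step count and risks**

Total step count: 7. Longest linear sequence: 7 steps (1 → 3 → 5 → 7 → 8 → 10 → 11 → 13).

Steps most likely to fail:

Step 5 (proposed new method). What may go wrong: the ester cycle may run with poor enantiofacial control or be outrun by unselective acyl transfer, and the aldehyde cycle may stall because the enaminol forms slowly at the doubly ortho-substituted aldehyde. The fallback uses known chemistry only, sets out from 8 and comes back at 10. Pyrrolidine in THF at 0 °C removes the activated enoate to give 2-[(2R)-but-3-en-2-yloxy]-6-[(tert-butyldimethylsilyl)oxy]-4-hydroxy-5-(3-methylbut-2-en-1-yl)benzaldehyde F1. Iminium catalysis with a diarylprolinol silyl ether (the enantiomer that gives the R benzylic centre) and (E)-hex-2-enal then effects Friedel–Crafts alkylation at C8 with hemiacetal closure onto the C7 oxygen, a known reaction of electron-rich phenols, giving the lactol (4R)-5-[(2R)-but-3-en-2-yloxy]-7-[(tert-butyldimethylsilyl)oxy]-2-hydroxy-8-(3-methylbut-2-en-1-yl)-4-propyl-3,4-dihydro-2H-chromene-6-carbaldehyde F2. Oxidation of the lactol with PhI(OAc)2 and catalytic 2,2,6,6-tetramethylpiperidin-1-oxyl gives 9, which is isolated in this variant. The chromanone ring is then closed by thiol-catalysed radical-chain hydroacylation (tert-dodecanethiol, 2,2'-azobis(2-methylpropionitrile), chlorobenzene, 80 °C; acyl radical, 6-exo-trig), which gives 10.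

Step 7. What may go wrong: incomplete facial discrimination in the C-protonation, or re-equilibration of C3 toward the trans epimer during desilylation and work-up. The fallback sets out from 11 and comes back at 13 and replaces kinetic by thermodynamic control: C3 is equilibrated with a catalytic amine base (1,8-diazabicyclo[5.4.0]undec-7-ene, MeCN, 25 °C), 13 is separated from 11 by preparative chromatography and recovered 11 is resubjected. It makes no new compound (F0).

Step 3. What may go wrong: etherification at the more hindered hydroxyl, allylic transposition (SN2′), or partial loss of configuration through an ion-pair pathway. The fallback sets out from 5 and comes back at 7 and sets C2 by catalyst control instead of by inversion of a chiral-pool alcohol: palladium-catalysed asymmetric allylic etherification of 5 with (E)-but-2-enyl methyl carbonate, Pd2(dba)3 and the appropriate enantiomer of N,N'-(cyclohexane-1,2-diyl)bis[2-(diphenylphosphino)benzamide], which should give the branched (R) ether at the less hindered hydroxyl. It makes no new compound (F0).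

Further compounds
F1 | step 5 | 2-[(2R)-but-3-en-2-yloxy]-6-[(tert-butyldimethylsilyl)oxy]-4-hydroxy-5-(3-methylbut-2-en-1-yl)benzaldehyde | Oc1cc(O[C@H](C)C=C)c(C=O)c(O[Si](C)(C)C(C)(C)C)c1CC=C(C)C
F2 | step 5 | (4R)-5-[(2R)-but-3-en-2-yloxy]-7-[(tert-butyldimethylsilyl)oxy]-2-hydroxy-8-(3-methylbut-2-en-1-yl)-4-propyl-3,4-dihydro-2H-chromene-6-carbaldehyde (lactol, both anomers) | CCC[C@@H]1CC(O)Oc2c1c(O[C@H](C)C=C)c(C=O)c(O[Si](C)(C)C(C)(C)C)c2CC=C(C)C
F0 | step 7 | none | none
F0 | step 3 | none | none
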